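**Strategy.** The upper flavan unit is built de novo and joined last, through C4–C8, to octa-O-benzyl-EGCG, itself assembled from (−)-epigallocatechin and tri-O-benzylgallic acid. Its pyran ring (O1, C2, C3, C4, C4a, C8a) is made from a five-membered ring: a racemic 2-aryl-benzofuran-3(2H)-one with a temporary allyl ester at C2 is enlarged by one carbon with TMSCHN2, the new carbon becoming C4 between the C3 carbonyl and C4a. The step exploits C4a of ring A, ortho or para to O1, O5 and O7, which migrates in preference to the ester-bearing C2. Deallylative decarboxylation, dynamic kinetic resolution hydrogenation (sets C2 and C3), C4 oxidation, 4β→8 coupling and hydrogenolysis follow.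

Key step: step 4

Assumption: the antipode of the ruthenium catalyst written in step 6 is taken to be the one matched to (2R,3R)-15; if the sense proves opposite, its mirror image is used with no other change.

Step 1
Reactants: 1 4,6-dihydroxybenzofuran-3(2H)-one; 2 benzyl bromide
Product: 3 4,6-bis(benzyloxy)benzofuran-3(2H)-one
Conditions: K2CO3, DMF, 60 °C
Reagents that add atoms: benzyl bromide, BrCc1ccccc1
Why: Williamson etherification of the two phenols, which are deprotonated by carbonate far more readily than the C2 methylene is C-alkylated.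

Step 2
Reactants: 3 4,6-bis(benzyloxy)benzofuran-3(2H)-one; 4 diallyl carbonate
Product: 5 allyl 4,6-bis(benzyloxy)-3-hydroxybenzofuran-2-carboxylate (enol form of the β-keto ester)
Conditions: NaH, THF, reflux; then AcOH
Reagents that add atoms: diallyl carbonate, C=CCOC(=O)OCC=C
Why: Claisen-type C-acylation of the ketone enolate by the carbonate, pulled to the C-acylated product by irreversible formation of the doubly stabilised sodium enolate of 5.

Step 3
Reactants: 5 allyl 4,6-bis(benzyloxy)-3-hydroxybenzofuran-2-carboxylate; 6 3,4-bis(benzyloxy)phenylboronic acid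
Product: 8 allyl 2-[3,4-bis(benzyloxy)phenyl]-4,6-bis(benzyloxy)-3-oxo-2,3-dihydrobenzofuran-2-carboxylate (racemic), via aryllead triacetate 7 (not isolated)
Conditions: Pb(OAc)4, Hg(OAc)2 (cat.), CHCl3, 40 °C (6 alone); then 5, pyridine, 60 °C
Reagents that add atoms: 3,4-bis(benzyloxy)phenylboronic acid, OB(O)c1ccc(OCc2ccccc2)c(OCc2ccccc2)c1
Why: Pinhey arylation, in which boron-to-lead exchange gives 7, the enol oxygen of 5 binds to lead and the aryl group is delivered to C2 by ligand coupling, forming the quaternary centre (racemic, destroyed again in step 5).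

Step 4
Reactants: 8 allyl 2-[3,4-bis(benzyloxy)phenyl]-4,6-bis(benzyloxy)-3-oxo-2,3-dihydrobenzofuran-2-carboxylate; 9 trimethylsilyldiazomethane
Product: 12 allyl 2-[3,4-bis(benzyloxy)phenyl]-5,7-bis(benzyloxy)-3-oxochromane-2-carboxylate (racemic), via diazonium betaine 10 (not isolated), via C4-silyl ketone 11 (not isolated)
Conditions: BF3·OEt2, CH2Cl2, −78 to −20 °C; then 1 M HCl, THF, rt
Reagents that add atoms: trimethylsilyldiazomethane, C[Si](C)(C)C=[N+]=[N-]
Why: The BF3-activated C3 carbonyl of 8 is attacked by the nucleophilic carbon of the diazoalkane to give betaine 10; the C3–C3a bond, antiperiplanar to the departing N2, then migrates to the diazo carbon as the carbonyl re-forms, so the carbon delivered by the reagent becomes C4 between C3 and C4a (Tiffeneau–Demjanov-type diazoalkane homologation; closest precedents are the aryl-migrating enlargements of 1-indanones to 2-tetralones and of isatins to quinolin-2-ones). No ring is closed: the five-membered furanone ring (O1, C2, C3, C3a, C7a) is enlarged to the six-membered pyranone (O1, C2, C3, C4, C4a, C8a) by this 1,2-shift. No stereocenter of the target is set here: C2 is quaternary and racemic, and the silicon-bearing C4 of 11 loses its silyl group on acidic work-up. The step needs migration of ring A instead of C2, and a single homologation; the first is secured because the ipso carbon lies ortho to O1 and to the 4-benzyloxy group and para to the 6-benzyloxy group (phenonium-like bridging), whereas C2 is fully substituted and carries the electron-withdrawing ester and the ring oxygen, and the second by the bulky α-silyl group of 11, which shields the new ketone until work-up. The C2 ester also removes the acidic C2–H, so the ketone cannot escape as the aromatic 3-hydroxybenzofuran, and it raises the electrophilicity of the carbonyl.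

Step 5
Reactants: 12 allyl 2-[3,4-bis(benzyloxy)phenyl]-5,7-bis(benzyloxy)-3-oxochromane-2-carboxylate
Product: 14 2-[3,4-bis(benzyloxy)phenyl]-5,7-bis(benzyloxy)chroman-3-one (racemic), via keto acid 13 (not isolated)
Conditions: Pd(PPh3)4 (cat.), HCO2H, Et3N, THF, 25 to 45 °C
Reagents that add atoms: none
Why: Zerovalent palladium ionises the allyl ester, formate reduces the allyl fragment to propene, and the freed β-keto acid 13 loses CO2 under the same mild conditions (Tsuji-type deallylation–decarboxylation), leaving a racemic C2 centre that is resolved dynamically in step 6.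

Step 6
Reactants: 14 2-[3,4-bis(benzyloxy)phenyl]-5,7-bis(benzyloxy)chroman-3-one
Product: 15 (2R,3R)-2-[3,4-bis(benzyloxy)phenyl]-5,7-bis(benzyloxy)chroman-3-ol (5,7,3',4'-tetra-O-benzylepicatechin; 2,3-cis)
Conditions: H2 (10 atm), RuCl2[(S)-xylbinap][(S)-daipen] (cat.), KOt-Bu (cat.), i-PrOH/THF, rt
Reagents that add atoms: none
Why: Under KOt-Bu the C2–H of 14 (α to the carbonyl, benzylic and α to oxygen) should epimerise faster than the ketone is reduced, and the ruthenium hydride of the matched catalyst adds to the carbonyl of the (2R) ketone from the face opposite the C2 aryl group, so C3 is set cis to C2 and both centres are fixed together (Noyori-type dynamic kinetic resolution hydrogenation of an α-aryl ketone).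

Step 7
Reactants: 15 (2R,3R)-5,7,3',4'-tetra-O-benzylepicatechin; 16 2-ethoxyethanol
Product: 17 (2R,3R,4S)-2-[3,4-bis(benzyloxy)phenyl]-5,7-bis(benzyloxy)-4-(2-ethoxyethoxy)chroman-3-ol (4β-ether; 3,4-trans)
Conditions: DDQ, CH2Cl2, rt
Reagents that add atoms: 2-ethoxyethanol, CCOCCO
Why: DDQ abstracts hydride from C4, the benzylic position stabilised by the three ring A oxygens, and the alcohol adds to the cation anti to the 3-hydroxyl (benzylic oxidation–etherification); the configuration of this centre is not critical because it is ionised again in step 10.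

Step 8
Reactants: 18 (−)-epigallocatechin; 2 benzyl bromide
Product: 19 5,7,3',4',5'-penta-O-benzyl-(−)-epigallocatechin
Conditions: K2CO3, DMF, 0 °C to rt, under argon
Reagents that add atoms: benzyl bromide, BrCc1ccccc1
Why: Williamson etherification of the five phenols under carbonate conditions that leave the far less acidic secondary 3-hydroxyl free and are mild enough not to epimerise C2.

Step 9
Reactants: 19 5,7,3',4',5'-penta-O-benzyl-(−)-epigallocatechin; 20 3,4,5-tris(benzyloxy)benzoic acid
Product: 21 octa-O-benzyl-(−)-epigallocatechin 3-O-gallate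
Conditions: DCC, DMAP, CH2Cl2, rt
Reagents that add atoms: 3,4,5-tris(benzyloxy)benzoic acid, OC(=O)c1cc(OCc2ccccc2)c(OCc2ccccc2)c(OCc2ccccc2)c1
Why: Steglich esterification, in which DCC activates the acid as its O-acylisourea and DMAP relays the acyl group to the hindered 3-hydroxyl; acylation occurs at oxygen, so C3 keeps its configuration.

Step 10
Reactants: 17 4β-(2-ethoxyethoxy)-5,7,3',4'-tetra-O-benzylepicatechin; 21 octa-O-benzyl-(−)-epigallocatechin 3-O-gallate
Product: 22 dodeca-O-benzyl epicatechin-(4β→8)-epigallocatechin 3-O-gallate (upper unit 2R,3R,4R with free 3-OH; lower unit 2R,3R)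
Conditions: TMSOTf (cat.), CH2Cl2, −78 °C, 21 in threefold excess; then Et3N
Reagents that add atoms: none
Why: TMSOTf ionises the C4 ether of 17 to the ring A-stabilised benzylic cation, which is attacked by C8 of 21 (the most nucleophilic and least hindered ring A position) from the β face, anti to the 3-hydroxyl and the 2-aryl group, so C4 is set 3,4-trans (4β); this is a Friedel–Crafts-type flavan-4-yl cation coupling, and the excess of 21 suppresses self-condensation of 17.

Step 11
Reactants: 22 dodeca-O-benzyl epicatechin-(4β→8)-epigallocatechin 3-O-gallate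
Product: 23 epicatechin-(4β→8)-epigallocatechin 3-O-gallate (target)
Conditions: H2 (1 atm), Pd(OH)2/C, THF/MeOH/H2O, rt
Reagents that add atoms: none
Why: Hydrogenolysis of the twelve benzyl ethers under neutral conditions that should leave the gallate ester, the interflavan bond and the five stereocenters untouched.

**Compound list**

1 | 4,6-dihydroxybenzofuran-3(2H)-one | O=C1COc2cc(O)cc(O)c12 | starting material
2 | benzyl bromide | BrCc1ccccc1 | starting material
3 | 4,6-bis(benzyloxy)benzofuran-3(2H)-one | O=C1COc2cc(OCc3ccccc3)cc(OCc3ccccc3)c12 | intermediate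
4 | diallyl carbonate | C=CCOC(=O)OCC=C | starting material
5 | allyl 4,6-bis(benzyloxy)-3-hydroxybenzofuran-2-carboxylate (enol tautomer) | C=CCOC(=O)c1oc2cc(OCc3ccccc3)cc(OCc3ccccc3)c2c1O | intermediate
6 | 3,4-bis(benzyloxy)phenylboronic acid | OB(O)c1ccc(OCc2ccccc2)c(OCc2ccccc2)c1 | starting material
7 | 3,4-bis(benzyloxy)phenyllead triacetate | CC(=O)O[Pb](OC(C)=O)(OC(C)=O)c1ccc(OCc2ccccc2)c(OCc2ccccc2)c1 | intermediate (not isolated)
8 | allyl 2-[3,4-bis(benzyloxy)phenyl]-4,6-bis(benzyloxy)-3-oxo-2,3-dihydrobenzofuran-2-carboxylate (racemic) | C=CCOC(=O)C1(c2ccc(OCc3ccccc3)c(OCc3ccccc3)c2)Oc2cc(OCc3ccccc3)cc(OCc3ccccc3)c2C1=O | intermediate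
9 | trimethylsilyldiazomethane | C[Si](C)(C)C=[N+]=[N-] | starting material
10 | diazonium betaine: allyl 2-aryl-4,6-bis(benzyloxy)-3-[diazonio(trimethylsilyl)methyl]-3-oxido-2,3-dihydrobenzofuran-2-carboxylate (drawn without the boron trifluoride on oxygen) | C=CCOC(=O)C1(c2ccc(OCc3ccccc3)c(OCc3ccccc3)c2)Oc2cc(OCc3ccccc3)cc(OCc3ccccc3)c2C1([O-])C([N+]#N)[Si](C)(C)C | intermediate (not isolated)
11 | allyl 2-[3,4-bis(benzyloxy)phenyl]-5,7-bis(benzyloxy)-3-oxo-4-(trimethylsilyl)chromane-2-carboxylate | C=CCOC(=O)C1(c2ccc(OCc3ccccc3)c(OCc3ccccc3)c2)Oc2cc(OCc3ccccc3)cc(OCc3ccccc3)c2C([Si](C)(C)C)C1=O | intermediate (not isolated)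
12 | allyl 2-[3,4-bis(benzyloxy)phenyl]-5,7-bis(benzyloxy)-3-oxochromane-2-carboxylate (racemic) | C=CCOC(=O)C1(c2ccc(OCc3ccccc3)c(OCc3ccccc3)c2)Oc2cc(OCc3ccccc3)cc(OCc3ccccc3)c2CC1=O | intermediate
13 | 2-[3,4-bis(benzyloxy)phenyl]-5,7-bis(benzyloxy)-3-oxochromane-2-carboxylic acid | OC(=O)C1(c2ccc(OCc3ccccc3)c(OCc3ccccc3)c2)Oc2cc(OCc3ccccc3)cc(OCc3ccccc3)c2CC1=O | intermediate (not isolated)
14 | 2-[3,4-bis(benzyloxy)phenyl]-5,7-bis(benzyloxy)chroman-3-one (racemic) | O=C1Cc2c(OCc3ccccc3)cc(OCc3ccccc3)cc2OC1c1ccc(OCc2ccccc2)c(OCc2ccccc2)c1 | intermediate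
15 | (2R,3R)-2-[3,4-bis(benzyloxy)phenyl]-5,7-bis(benzyloxy)chroman-3-ol (tetra-O-benzylepicatechin) | O[C@@H]1Cc2c(OCc3ccccc3)cc(OCc3ccccc3)cc2O[C@@H]1c1ccc(OCc2ccccc2)c(OCc2ccccc2)c1 | intermediate
16 | 2-ethoxyethanol | CCOCCO | starting material
17 | (2R,3R,4S)-2-[3,4-bis(benzyloxy)phenyl]-5,7-bis(benzyloxy)-4-(2-ethoxyethoxy)chroman-3-ol (4β-ether) | O[C@@H]1[C@@H](OCCOCC)c2c(OCc3ccccc3)cc(OCc3ccccc3)cc2O[C@@H]1c1ccc(OCc2ccccc2)c(OCc2ccccc2)c1 | intermediate
18 | (−)-epigallocatechin, (2R,3R) | O[C@@H]1Cc2c(O)cc(O)cc2O[C@@H]1c1cc(O)c(O)c(O)c1 | starting material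
19 | 5,7,3',4',5'-penta-O-benzyl-(−)-epigallocatechin | O[C@@H]1Cc2c(OCc3ccccc3)cc(OCc3ccccc3)cc2O[C@@H]1c1cc(OCc2ccccc2)c(OCc2ccccc2)c(OCc2ccccc2)c1 | intermediate
20 | 3,4,5-tris(benzyloxy)benzoic acid (tri-O-benzylgallic acid) | OC(=O)c1cc(OCc2ccccc2)c(OCc2ccccc2)c(OCc2ccccc2)c1 | starting material
21 | octa-O-benzyl-(−)-epigallocatechin 3-O-gallate | O=C(O[C@@H]1Cc2c(OCc3ccccc3)cc(OCc3ccccc3)cc2O[C@@H]1c1cc(OCc2ccccc2)c(OCc2ccccc2)c(OCc2ccccc2)c1)c1cc(OCc2ccccc2)c(OCc2ccccc2)c(OCc2ccccc2)c1 | intermediate
22 | dodeca-O-benzyl epicatechin-(4β→8)-epigallocatechin 3-O-gallate (upper unit 2R,3R,4R, 3-OH free; lower unit 2R,3R) | O=C(O[C@@H]1Cc2c(OCc5ccccc5)cc(OCc5ccccc5)c([C@H]3c4c(OCc5ccccc5)cc(OCc5ccccc5)cc4O[C@H](c4ccc(OCc5ccccc5)c(OCc5ccccc5)c4)[C@@H]3O)c2O[C@@H]1c1cc(OCc2ccccc2)c(OCc2ccccc2)c(OCc2ccccc2)c1)c1cc(OCc2ccccc2)c(OCc2ccccc2)c(OCc2ccccc2)c1 | intermediate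
23 | epicatechin-(4β→8)-epigallocatechin 3-O-gallate: (2R,3R)-8-[(2R,3R,4R)-2-(3,4-dihydroxyphenyl)-3,5,7-trihydroxychroman-4-yl]-5,7-dihydroxy-2-(3,4,5-trihydroxyphenyl)chroman-3-yl 3,4,5-trihydroxybenzoate | O=C(O[C@@H]1Cc2c(O)cc(O)c([C@H]3c4c(O)cc(O)cc4O[C@H](c4ccc(O)c(O)c4)[C@@H]3O)c2O[C@@H]1c1cc(O)c(O)c(O)c1)c1cc(O)c(O)c(O)c1 | target

**Step count.** Total: 11 steps. Longest linear sequence: 9 steps (steps 1–7, 10 and 11); steps 8 and 9 form the two-step side branch.

**Steps most likely to fail**

Step 4 (key step). The diazoalkane may add only slowly to a carbonyl that is flanked by a quaternary centre and a peri benzyloxy group and deactivated by the ring A donors. The betaine may also close to the spiro-epoxide instead of rearranging, or the product may be homologated a second time. The fallback sets out from 8 and returns at 12. Dibromomethyllithium (from CH2Br2 and lithium 2,2,6,6-tetramethylpiperidide, THF, −95 °C) is added to the C3 ketone to give the dibromomethyl carbinol F1. Treatment with n-BuLi (2 equiv) at −95 to −78 °C should then trigger bromine–lithium exchange and the β-oxido carbenoid rearrangement with migration of ring A, and protonation on work-up gives 12. The hindered quaternary ester is expected to survive at this temperature.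

Step 6. Epimerisation at C2 may be slower than reduction, which would leave only a kinetic resolution, or the catalyst may discriminate poorly between the faces of a ketone flanked by two sp3 carbons. The fallback sets out from 14 and returns at 15. LiBH(s-Bu)3 (THF, −78 °C) reduces 14 anti to the C2 aryl group to the racemic cis-alcohol, that is 15 together with its (2S,3S) enantiomer F2. Esterification with (S)-2-methoxy-2-phenylacetic acid (DCC, DMAP) gives the diastereomeric esters F3 (from 15) and F4 (from F2), which are separated by chromatography. Saponification of F3 (LiOH, THF/H2O) returns 15.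

Step 3. Ligand coupling at the hindered, ester-bearing enol carbon may be outrun by O-arylation or by decomposition of the electron-rich aryllead reagent to biaryl. The fallback sets out from 5 and returns at 8. Catechol is oxidised (NaIO4, CH2Cl2/H2O, 0 °C) to o-benzoquinone F5. The enol 5 is added to it in a conjugate fashion to give the C2-(3,4-dihydroxyphenyl) adduct, the catechol F6. Benzylation of its two phenols (benzyl bromide, K2CO3, DMF) then gives 8.

**Further compounds**

F1 | step 4 | allyl 2-[3,4-bis(benzyloxy)phenyl]-4,6-bis(benzyloxy)-3-(dibromomethyl)-3-hydroxy-2,3-dihydrobenzofuran-2-carboxylate (racemic) | C=CCOC(=O)C1(c2ccc(OCc3ccccc3)c(OCc3ccccc3)c2)Oc2cc(OCc3ccccc3)cc(OCc3ccccc3)c2C1(O)C(Br)Br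
F2 | step 6 | (2S,3S)-2-[3,4-bis(benzyloxy)phenyl]-5,7-bis(benzyloxy)chroman-3-ol (enantiomer of 15, formed with 15 as the racemate) | O[C@H]1Cc2c(OCc3ccccc3)cc(OCc3ccccc3)cc2O[C@H]1c1ccc(OCc2ccccc2)c(OCc2ccccc2)c1
F3 | step 6 | (2R,3R)-2-[3,4-bis(benzyloxy)phenyl]-5,7-bis(benzyloxy)chroman-3-yl (S)-2-methoxy-2-phenylacetate | CO[C@H](C(=O)O[C@@H]1Cc2c(OCc3ccccc3)cc(OCc3ccccc3)cc2O[C@@H]1c1ccc(OCc2ccccc2)c(OCc2ccccc2)c1)c1ccccc1
F4 | step 6 | (2S,3S)-2-[3,4-bis(benzyloxy)phenyl]-5,7-bis(benzyloxy)chroman-3-yl (S)-2-methoxy-2-phenylacetate | CO[C@H](C(=O)O[C@H]1Cc2c(OCc3ccccc3)cc(OCc3ccccc3)cc2O[C@H]1c1ccc(OCc2ccccc2)c(OCc2ccccc2)c1)c1ccccc1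
F5 | step 3 | o-benzoquinone (cyclohexa-3,5-diene-1,2-dione) | O=C1C=CC=CC1=O
F6 | step 3 | allyl 4,6-bis(benzyloxy)-2-(3,4-dihydroxyphenyl)-3-oxo-2,3-dihydrobenzofuran-2-carboxylate (racemic) | C=CCOC(=O)C1(c2ccc(O)c(O)c2)Oc2cc(OCc3ccccc3)cc(OCc3ccccc3)c2C1=O
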